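The route rests on cutting C7–C8 in the carbocycle (ring B) of the tetrahydroquinoline. C8 is the picolylic carbon on C8a, ortho to the C5-bearing C4a of the pyridine (ring A). The six atoms C8–C8a–C4a–C5–C6–C7 can therefore be a hexatriene. The precursor is a monocyclic pyridyl allene, ArC(R)=C=CH2, flanked by a plain methyl group (future C8). Heating moves one methyl hydrogen to the central allene carbon ([1,5]-shift), and the resulting aza-ortho-xylylene closes by 6π electrocyclisation. This gives C–H functionalisation, the C7–C8 bond and ring B in one reagent-free operation. The C5=C6 olefin left behind is then hydrogenated enantioselectively to set 5R. N-oxidation ends the route.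

Key step: step 5

Remark: all intermediates carry the atom numbering of the target (N1, C2, C3, C4, C4a, C5–C8, C8a; ring A = pyridine, ring B = carbocycle). By the CIP rules (C4a > C6 > C1' of the side chain > H) the stereocentre C5 of the target is R.

Step 1
Reactants: 1 3,4-dimethoxy-2-methylpyridine
Product: 2 3,4-dimethoxy-2,6-dimethylpyridine
Conditions: tBuOOAc (2.5 equiv), [Ir(dF(CF3)ppy)2(dtbbpy)]PF6 (1 mol %), TFA/MeCN 1:1, blue LED, rt
Reagents that add atoms: tert-butyl peracetate, CC(=O)OOC(C)(C)C
Why: Photoredox Minisci reaction in which the methyl radical released by β-scission of the tert-butoxyl radical adds to the protonated pyridine only at C8a, because C2 and C4, the other positions open to nucleophilic radicals, are already substituted, so neither regioisomers nor over-methylation can arise.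

Step 2
Reactants: 2 3,4-dimethoxy-2,6-dimethylpyridine
Product: 3 3-bromo-4,5-dimethoxy-2,6-dimethylpyridine
Conditions: NBS (1.1 equiv), MeCN, dark, 60 °C
Reagents that add atoms: N-bromosuccinimide (NBS), O=C1CCC(=O)N1Br
Why: Electrophilic aromatic bromination in which C4a is the only ring C–H left and lies ortho to the 4-methoxy donor, while exclusion of light and initiators keeps the two methyl groups out of radical bromination.

Step 3
Reactants: 3 3-bromo-4,5-dimethoxy-2,6-dimethylpyridine; 4 3-methoxyprop-1-yne (methyl propargyl ether)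
Product: 5 3,4-dimethoxy-5-(3-methoxyprop-1-yn-1-yl)-2,6-dimethylpyridine
Conditions: PdCl2(MeCN)2 (3 mol %), XPhos (9 mol %), Cs2CO3, MeCN, 80 °C, sealed tube
Reagents that add atoms: none
Why: Copper-free Sonogashira coupling in which the bulky, electron-rich phosphine lets zerovalent palladium insert into the doubly ortho-substituted C–Br bond, the slim alkyne is an undemanding partner and the propargylic methyl ether is inert to palladium.

Step 4
Reactants: 5 3,4-dimethoxy-5-(3-methoxyprop-1-yn-1-yl)-2,6-dimethylpyridine; 6 (5-bromopentyl)benzene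
Product: 8 3,4-dimethoxy-2,6-dimethyl-5-(8-phenylocta-1,2-dien-3-yl)pyridine, via 5-phenylpentylmagnesium bromide 7 (not isolated)
Conditions: 6, Mg, Et2O, reflux; then 5, CuBr (10 mol %), Et2O, 0 °C to rt; aq NH4Cl
Reagents that add atoms: magnesium, [Mg] (kept only in 7)
Why: Copper-catalysed SN2' substitution of a 1-methoxyalk-2-yne by a Grignard reagent, the classical route to 1,1-disubstituted allenes, in which the alkyl group is delivered to the aryl-bearing alkyne carbon (C5) with loss of methoxide from C7, and no stereo element arises because the allene terminus is CH2.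

Step 5
Reactants: 8 3,4-dimethoxy-2,6-dimethyl-5-(8-phenylocta-1,2-dien-3-yl)pyridine
Product: 10 3,4-dimethoxy-2-methyl-5-(5-phenylpentyl)-7,8-dihydroquinoline, via aza-ortho-xylylene 9 (not isolated)
Conditions: o-dichlorobenzene (0.02 M), BHT (10 mol %), Ar, 200 °C, sealed tube
Reagents that add atoms: none
Why: On heating, one hydrogen of the C8 methyl group migrates suprafacially to the central allene carbon C6 in an aromatic [1,5]-sigmatropic shift across C8–C8a=C4a–C5=C6, which dearomatises ring A to the aza-ortho-xylylene 9 with the new vinyl group C6=C7 held inside, cis to C8a. The hexatriene C8=C8a–C4a=C5–C6=C7 of 9 then closes by a thermal disrotatory 6π electrocyclisation that forms the C7–C8 σ bond, closes the six-membered ring B and restores the pyridine. The closest known reaction type is the thermal conversion of ortho-methylaryl allenes into 1,2-dihydronaphthalenes by the same two pericyclic events. No stereocentre is formed, since C7 and C8 become CH2 groups and C5 stays trigonal until step 6. The step needs site selectivity among the C–H donors, and geometry secures it: only the C8 methyl sits 1,5 to C6, the C2 methyl lies on the far side of ring A, and the 4-methoxy hydrogens would need a seven-membered, non-pericyclic array. High dilution, a radical inhibitor and exclusion of air should hold back allene dimerisation, intermolecular O-to-N methyl transfer and aromatisation to the quinoline.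

Step 6
Reactants: 10 3,4-dimethoxy-2-methyl-5-(5-phenylpentyl)-7,8-dihydroquinoline
Product: 11 (5R)-3,4-dimethoxy-2-methyl-5-(5-phenylpentyl)-5,6,7,8-tetrahydroquinoline
Conditions: [Ir(cod)(Cy2-ThrePHOX)]BArF (2 mol %, ligand antipode chosen for Si-face delivery at C5), H2 (50 bar), CH2Cl2, rt
Reagents that add atoms: none
Why: Iridium-catalysed asymmetric hydrogenation of an unfunctionalised trisubstituted olefin, established for 1-alkyl-3,4-dihydronaphthalenes, in which the chiral N,P ligand tells the flat ring A from the alkyl chain and delivers H2 to the Si face of C5 to set 5R, while the ring nitrogen, flanked by the C2 methyl and C8 methylene groups as in 2,6-lutidine, should not block the metal.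

Step 7
Reactants: 11 (5R)-3,4-dimethoxy-2-methyl-5-(5-phenylpentyl)-5,6,7,8-tetrahydroquinoline
Product: 12 (5R)-3,4-dimethoxy-2-methyl-5-(5-phenylpentyl)-5,6,7,8-tetrahydroquinoline 1-oxide
Conditions: mCPBA (1.2 equiv), CH2Cl2, 0 °C to rt
Reagents that add atoms: 3-chloroperoxybenzoic acid (mCPBA), OOC(=O)c1cccc(Cl)c1
Why: Peracid N-oxidation of an electron-rich pyridine in a molecule that holds no olefin any more, with ethers and the phenyl ring inert and C5 untouched, so the 5R configuration is retained.

Compound list
1 | 3,4-dimethoxy-2-methylpyridine | COc1ccnc(C)c1OC | starting material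
2 | 3,4-dimethoxy-2,6-dimethylpyridine | COc1cc(C)nc(C)c1OC | intermediate
3 | 3-bromo-4,5-dimethoxy-2,6-dimethylpyridine | COc1c(Br)c(C)nc(C)c1OC | intermediate
4 | 3-methoxyprop-1-yne (methyl propargyl ether) | C#CCOC | starting material
5 | 3,4-dimethoxy-5-(3-methoxyprop-1-yn-1-yl)-2,6-dimethylpyridine | COCC#Cc1c(C)nc(C)c(OC)c1OC | intermediate
6 | (5-bromopentyl)benzene | BrCCCCCc1ccccc1 | starting material
7 | 5-phenylpentylmagnesium bromide | Br[Mg]CCCCCc1ccccc1 | intermediate
8 | 3,4-dimethoxy-2,6-dimethyl-5-(8-phenylocta-1,2-dien-3-yl)pyridine | C=C=C(CCCCCc1ccccc1)c1c(C)nc(C)c(OC)c1OC | intermediate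
9 | (5E)-3,4-dimethoxy-2-methyl-6-methylidene-5-(8-phenyloct-1-en-3-ylidene)-5,6-dihydropyridine (aza-ortho-xylylene, vinyl group cis to C8a) | C=C/C(CCCCCc1ccccc1)=C1\C(=C)N=C(C)C(OC)=C1OC | intermediate
10 | 3,4-dimethoxy-2-methyl-5-(5-phenylpentyl)-7,8-dihydroquinoline | COc1c(OC)c(C)nc2c1C(CCCCCc1ccccc1)=CCC2 | intermediate
11 | (5R)-3,4-dimethoxy-2-methyl-5-(5-phenylpentyl)-5,6,7,8-tetrahydroquinoline | COc1c(OC)c(C)nc2c1[C@H](CCCCCc1ccccc1)CCC2 | intermediate
12 | (5R)-3,4-dimethoxy-2-methyl-5-(5-phenylpentyl)-5,6,7,8-tetrahydroquinoline 1-oxide | COc1c(OC)c(C)[n+]([O-])c2c1[C@H](CCCCCc1ccccc1)CCC2 | target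

Total step count: 7
Longest linear sequence: 7 steps (1 to 12)

Steps most likely to fail

Step 5. The dearomatising hydrogen shift may need a temperature at which allene dimerisation and methyl transfer from the 4-methoxy group to nitrogen compete. The in-plane clash between the side chain and the 4-methoxy group raises the barrier further.
- **Fallback:** it sets out from 3 and comes back at 11, bypassing steps 3 to 6. Ring B is still closed at C7–C8, but ionically and with C5 set beforehand.
- A Heck reaction of 3 with methyl acrylate (Pd(OAc)2, P(o-tol)3, K2CO3, DMF, 110 °C) should give methyl (E)-3-(4,5-dimethoxy-2,6-dimethylpyridin-3-yl)prop-2-enoate F1.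
- Conjugate addition of Grignard reagent 7 under CuI/Tol-BINAP catalysis (tBuOMe, −40 °C, ligand antipode chosen for R) should give methyl (3R)-3-(4,5-dimethoxy-2,6-dimethylpyridin-3-yl)-8-phenyloctanoate F2.
- LiAlH4 in THF should give (3R)-3-(4,5-dimethoxy-2,6-dimethylpyridin-3-yl)-8-phenyloctan-1-ol F3.
- MsCl/Et3N should give (3R)-3-(4,5-dimethoxy-2,6-dimethylpyridin-3-yl)-8-phenyloctyl methanesulfonate F4.
- LDA in dilute THF (−78 °C to rt) lithiates the picolylic methyl groups reversibly. Only the C8 carbanion can reach C7 (6-exo-tet), so 11 should result.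

Step 6. Facial selectivity may be poor because the peri 4-methoxy group twists the olefin out of the plane of ring A. The acidic iridium hydrides may also be quenched by the basic nitrogen.
- **Fallback:** it sets out from 10 and comes back at 11, replacing asymmetric catalysis by resolution.
- Hydrogenation over Pd/C (H2, 1 bar, EtOH) should give racemic 3,4-dimethoxy-2-methyl-5-(5-phenylpentyl)-5,6,7,8-tetrahydroquinoline F5.
- Preparative supercritical-fluid chromatography on an amylose carbamate phase separates F5 into 11 and (5S)-3,4-dimethoxy-2-methyl-5-(5-phenylpentyl)-5,6,7,8-tetrahydroquinoline F6.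

Step 4. Direct substitution at the propargylic CH2 may compete with SN2' attack at the alkyne carbon, which is shielded by the doubly ortho-substituted ring. Ionisation of the poor methoxide leaving group may also be sluggish.
- **Fallback:** it sets out from 3 and 6 and comes back at 8, with the polarity of the coupling reversed.
- The dianion of propargyl alcohol (nBuLi, 2 equiv, THF/DMPU) is alkylated with 6 to 8-phenyloct-2-yn-1-ol F7.
- ClCO2Me/pyridine turns F7 into methyl 8-phenyloct-2-yn-1-yl carbonate F8.
- Bromine–lithium exchange on 3 (nBuLi, THF, −78 °C) gives (4,5-dimethoxy-2,6-dimethylpyridin-3-yl)lithium F9.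
- ZnCl2 converts F9 into (4,5-dimethoxy-2,6-dimethylpyridin-3-yl)zinc chloride F10.
- Pd(PPh3)4 (5 mol %, THF, rt) ionises the unhindered carbonate to an allenylpalladium species that bears the metal on the alkyl-substituted carbon. Transmetalation and reductive elimination should give 8.

Further compounds
F1 | step 5 | methyl (E)-3-(4,5-dimethoxy-2,6-dimethylpyridin-3-yl)prop-2-enoate | COC(=O)/C=C/c1c(C)nc(C)c(OC)c1OC
F2 | step 5 | methyl (3R)-3-(4,5-dimethoxy-2,6-dimethylpyridin-3-yl)-8-phenyloctanoate | COC(=O)C[C@@H](CCCCCc1ccccc1)c1c(C)nc(C)c(OC)c1OC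
F3 | step 5 | (3R)-3-(4,5-dimethoxy-2,6-dimethylpyridin-3-yl)-8-phenyloctan-1-ol | OCC[C@@H](CCCCCc1ccccc1)c1c(C)nc(C)c(OC)c1OC
F4 | step 5 | (3R)-3-(4,5-dimethoxy-2,6-dimethylpyridin-3-yl)-8-phenyloctyl methanesulfonate | CS(=O)(=O)OCC[C@@H](CCCCCc1ccccc1)c1c(C)nc(C)c(OC)c1OC
F5 | step 6 | racemic 3,4-dimethoxy-2-methyl-5-(5-phenylpentyl)-5,6,7,8-tetrahydroquinoline | COc1c(OC)c(C)nc2c1C(CCCCCc1ccccc1)CCC2
F6 | step 6 | (5S)-3,4-dimethoxy-2-methyl-5-(5-phenylpentyl)-5,6,7,8-tetrahydroquinoline | COc1c(OC)c(C)nc2c1[C@@H](CCCCCc1ccccc1)CCC2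
F7 | step 4 | 8-phenyloct-2-yn-1-ol | OCC#CCCCCCc1ccccc1
F8 | step 4 | methyl 8-phenyloct-2-yn-1-yl carbonate | COC(=O)OCC#CCCCCCc1ccccc1
F9 | step 4 | (4,5-dimethoxy-2,6-dimethylpyridin-3-yl)lithium | [Li]c1c(C)nc(C)c(OC)c1OC
F10 | step 4 | (4,5-dimethoxy-2,6-dimethylpyridin-3-yl)zinc chloride | Cl[Zn]c1c(C)nc(C)c(OC)c1OC
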